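**Assumption:** compounds 1, 2, 5, 16 and 22 are taken as commercial (5 derives from L-glutamic acid, 1 from the Roche ester); locants C1–C15 in the comments are the usual germacranolide ones (C1 ketone, C3 carbinol, C4 with methyl C15, C6 lactone oxygen, C7, C8 angelate, C10 with methyl C14 and acetate, C11–C13 methylene lactone).

## Retrosynthetic overview

1. Target 25 ⇐ 24 (Si–O cleavage) ⇐ 21 (angelate put on the free C8–OH).
2. 21 ⇐ 19: the C6–C7 bond is made by an electrochemical chromium-catalysed allylation that closes the ten-membered carbocycle first; the γ-lactone (second ring) closes on acidic work-up.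
3. 19 ⇐ 15: Morita–Baylis–Hillman reaction at C7, allylic bromide, alkene cleavage to the C6 aldehyde.
4. 15 ⇐ 11 + 4: C2–C3 bond by a Felkin-controlled Mukaiyama aldol.
5. 11 ⇐ lactone 5 (C8 bought, C10 by enolate hydroxylation); 4 ⇐ bromo alcohol 1 (C4 bought).

## Route

Step 1
Reactants: 1 (R)-3-bromo-2-methylpropan-1-ol; 2 vinylmagnesium bromide
Product: 3 (S)-2-methylpent-4-en-1-ol
Conditions: 2 (3 equiv), Li2CuCl4 (5 mol %), THF, –20 → 0 °C
Reagents that add atoms: none
Why: Copper-catalysed (Kochi-type) cross-coupling of the primary bromide, the first equivalent of Grignard reagent only deprotonating the alcohol, leaves the bought stereocentre (future C4) untouched.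

Step 2
Reactants: 3 (S)-2-methylpent-4-en-1-ol
Product: 4 (S)-2-methylpent-4-enal
Conditions: TEMPO (10 mol %), PhI(OAc)2, CH2Cl2, 0 °C → rt; used at once as a CH2Cl2 solution
Reagents that add atoms: none
Why: Oxoammonium (TEMPO) oxidation under buffer-free, non-basic conditions gives the volatile α-methyl aldehyde without epimerisation.

Step 3
Reactants: 5 (S)-5-(hydroxymethyl)dihydrofuran-2(3H)-one
Product: 6 (S)-5-{[(triethylsilyl)oxy]methyl}dihydrofuran-2(3H)-one
Conditions: Et3SiCl, imidazole, CH2Cl2, 0 °C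
Reagents that add atoms: chlorotriethylsilane, CC[Si](Cl)(CC)CC
Why: Standard silylation of the primary alcohol gives a group that shields one lactone face and can later be oxidised directly to the aldehyde.

Step 4
Reactants: 6 (S)-5-{[(triethylsilyl)oxy]methyl}dihydrofuran-2(3H)-one
Product: 7 (3R,5S)-3-methyl-5-{[(triethylsilyl)oxy]methyl}dihydrofuran-2(3H)-one
Conditions: LiN(iPr)2, THF, –78 °C; MeI, –78 → –40 °C
Reagents that add atoms: iodomethane, CI
Why: Lactone enolate alkylation occurs anti to the C5 silyloxymethyl group (trans product), although this centre is planarised again in the next step.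

Step 5
Reactants: 7 (3R,5S)-3-methyl-5-{[(triethylsilyl)oxy]methyl}dihydrofuran-2(3H)-one
Product: 8 (3R,5S)-3-hydroxy-3-methyl-5-{[(triethylsilyl)oxy]methyl}dihydrofuran-2(3H)-one
Conditions: KN(SiMe3)2, THF, –78 °C; MoO(O2)2(pyridine)(HMPA), –78 → –40 °C
Reagents that add atoms: oxodiperoxymolybdenum(pyridine)(HMPA), O=[Mo]12(OO1)OO2.c1ccncc1.CN(C)P(=O)(N(C)C)N(C)C
Why: Vedejs enolate hydroxylation delivers oxygen to the enolate face anti to the C5 substituent, so the bought centre (future C8) sets the quaternary carbinol (future C10, R).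

Step 6
Reactants: 8 (3R,5S)-3-hydroxy-3-methyl-5-{[(triethylsilyl)oxy]methyl}dihydrofuran-2(3H)-one
Product: 9 (3R,5S)-3,5-dihydroxy-3-methyl-6-[(triethylsilyl)oxy]hexan-2-one
Conditions: MeLi (2.2 equiv), THF, –78 °C; aqueous work-up at –78 °C
Reagents that add atoms: methyllithium, [Li]C
Why: Mono-addition of methyllithium to the lactone (the tetrahedral lactolate is stable at –78 °C) gives the methyl ketone, in equilibrium with its cyclic hemiketal, with both stereocentres untouched.

Step 7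
Reactants: 9 (3R,5S)-3,5-dihydroxy-3-methyl-6-[(triethylsilyl)oxy]hexan-2-one
Product: 10 (3R,5S)-3-hydroxy-3-methyl-5,6-bis[(triethylsilyl)oxy]hexan-2-one
Conditions: Et3SiCl (1.1 equiv), imidazole, DMF, 0 °C
Reagents that add atoms: chlorotriethylsilane, CC[Si](Cl)(CC)CC
Why: Silylation takes the secondary hydroxyl of the open-chain form much faster than the tertiary or hemiketal hydroxyl.

Step 8
Reactants: 10 (3R,5S)-3-hydroxy-3-methyl-5,6-bis[(triethylsilyl)oxy]hexan-2-one
Product: 11 (3R,5S)-3-methyl-2-oxo-5,6-bis[(triethylsilyl)oxy]hexan-3-yl acetate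
Conditions: Ac2O, DMAP, Et3N, CH2Cl2, rt → 35 °C
Reagents that add atoms: acetic anhydride, CC(=O)OC(C)=O
Why: DMAP-catalysed acylation puts the acetate on the only free (tertiary) hydroxyl while the molecule is still small and robust.

Step 9
Reactants: 11 (3R,5S)-3-methyl-2-oxo-5,6-bis[(triethylsilyl)oxy]hexan-3-yl acetate; 4 (S)-2-methylpent-4-enal
Product: 13 (2S,4R,7S,8S)-7-hydroxy-4,8-dimethyl-5-oxo-1,2-bis[(triethylsilyl)oxy]undec-10-en-4-yl acetate, via silyl enol ether 12 (not isolated)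
Conditions: Me3SiOTf, Et3N, CH2Cl2, 0 °C; solvent exchange; 4 (1.5 equiv), BF3·OEt2, CH2Cl2, –78 °C
Reagents that add atoms: none
Why: Mukaiyama aldol of the only possible enol silane through an open transition state adds to the α-methyl aldehyde in the Felkin–Anh sense, giving the 3,4-syn adduct so that C4 (S) sets C3 (S); a dr of roughly 6–10:1 is expected and the minor epimer is removed by chromatography.

Step 10
Reactants: 13 (2S,4R,7S,8S)-7-hydroxy-4,8-dimethyl-5-oxo-1,2-bis[(triethylsilyl)oxy]undec-10-en-4-yl acetate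
Product: 14 (2S,4R,7S,8S)-7-[(tert-butyldimethylsilyl)oxy]-4,8-dimethyl-5-oxo-1,2-bis[(triethylsilyl)oxy]undec-10-en-4-yl acetate
Conditions: tBuMe2SiOTf, 2,6-lutidine, CH2Cl2, –78 °C
Reagents that add atoms: tert-butyldimethylsilyl trifluoromethanesulfonate, CC(C)(C)[Si](C)(C)OS(=O)(=O)C(F)(F)F
Why: Low-temperature silylation protects the β-hydroxy ketone without retro-aldol, so that C3–OH cannot later form a lactol with the C6 aldehyde or compete for the angelate.

Step 11
Reactants: 14 (2S,4R,7S,8S)-7-[(tert-butyldimethylsilyl)oxy]-4,8-dimethyl-5-oxo-1,2-bis[(triethylsilyl)oxy]undec-10-en-4-yl acetate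
Product: 15 (2S,4R,7S,8S)-7-[(tert-butyldimethylsilyl)oxy]-4,8-dimethyl-1,5-dioxo-2-[(triethylsilyl)oxy]undec-10-en-4-yl acetate
Conditions: (COCl)2, DMSO, CH2Cl2, –78 → –30 °C; Et3N, –78 → 0 °C
Reagents that add atoms: none
Why: Swern conditions cleave and oxidise a primary triethylsilyl ether directly to the aldehyde while secondary triethylsilyl and tert-butyldimethylsilyl ethers survive.

Step 12
Reactants: 15 (2S,4R,7S,8S)-7-[(tert-butyldimethylsilyl)oxy]-4,8-dimethyl-1,5-dioxo-2-[(triethylsilyl)oxy]undec-10-en-4-yl acetate; 16 methyl acrylate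
Product: 17 methyl (4S,6R,9S,10S)-6-acetoxy-9-[(tert-butyldimethylsilyl)oxy]-3-hydroxy-6,10-dimethyl-2-methylidene-7-oxo-4-[(triethylsilyl)oxy]tridec-12-enoate (both C3 epimers)
Conditions: 16 (10 equiv), DABCO (1 equiv), MeOH, rt, 3 d
Reagents that add atoms: none
Why: Morita–Baylis–Hillman reaction of the activated α-silyloxy aldehyde (the hindered ketone does not react) attaches C11–C13; the new carbinol centre is irrelevant because it becomes sp2 in the next step.

Step 13
Reactants: 17 methyl (4S,6R,9S,10S)-6-acetoxy-9-[(tert-butyldimethylsilyl)oxy]-3-hydroxy-6,10-dimethyl-2-methylidene-7-oxo-4-[(triethylsilyl)oxy]tridec-12-enoate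
Product: 18 methyl (2Z,4S,6R,9S,10S)-6-acetoxy-2-(bromomethyl)-9-[(tert-butyldimethylsilyl)oxy]-6,10-dimethyl-7-oxo-4-[(triethylsilyl)oxy]trideca-2,12-dienoate
Conditions: NBS, Me2S, CH2Cl2, –30 → 0 °C
Reagents that add atoms: N-bromosuccinimide, O=C1CCC(=O)N1Br
Why: Corey–Kim-type activation of the allylic alcohol followed by SN2′ attack of bromide at the methylene terminus gives the thermodynamic (Z)-2-(bromomethyl)enoate without touching the terminal alkene.

Step 14
Reactants: 18 methyl (2Z,4S,6R,9S,10S)-6-acetoxy-2-(bromomethyl)-9-[(tert-butyldimethylsilyl)oxy]-6,10-dimethyl-7-oxo-4-[(triethylsilyl)oxy]trideca-2,12-dienoate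
Product: 19 methyl (2Z,4S,6R,9S,10S)-6-acetoxy-2-(bromomethyl)-9-[(tert-butyldimethylsilyl)oxy]-6,10-dimethyl-7,12-dioxo-4-[(triethylsilyl)oxy]dodec-2-enoate
Conditions: OsO4 (2 mol %), NaIO4, 2,6-lutidine, dioxane–H2O (3:1), rt; used crude
Reagents that add atoms: sodium periodate, [Na+].[O-]I(=O)(=O)=O
Why: Lemieux–Johnson cleavage is selective because the monosubstituted alkene is dihydroxylated far faster than the electron-poor trisubstituted enoate.

Step 15
Reactants: 19 methyl (2Z,4S,6R,9S,10S)-6-acetoxy-2-(bromomethyl)-9-[(tert-butyldimethylsilyl)oxy]-6,10-dimethyl-7,12-dioxo-4-[(triethylsilyl)oxy]dodec-2-enoate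
Product: 21 (3aR,4S,6R,9S,10S,11aR)-9-[(tert-butyldimethylsilyl)oxy]-4-hydroxy-6,10-dimethyl-3-methylidene-2,7-dioxododecahydrocyclodeca[b]furan-6-yl acetate, via macrocyclic trimethylsilyl ether 20 (not isolated)
Conditions: CrCl3 (15 mol %), 4,4′,4″-tri-tert-butyl-2,2′:6′,2″-terpyridine (17 mol %), Me3SiCl (2 equiv), nBu4NBr (0.1 M), DMF, undivided cell, Al anode, Ni-foam cathode, 3 mA (2.3 F/mol), 19 added by syringe pump to 2 mM, rt; then 1 M HCl, THF, 0 °C → rt
Reagents that add atoms: none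
Why: Proposed new method: cathodic reduction keeps a bulky terpyridine-ligated divalent chromium catalyst turning over (sacrificial Al anode, Me3SiCl frees trivalent chromium from the alkoxide), the allyl bromide gives an allylchromium that adds to the C6 aldehyde through a chair transition state with C5 and C8 equatorial (anti adduct, hence the trans lactone) on the allyl face that carries the C9 tether and is opposite the C8 OSiEt3 group with C8–H eclipsing the enoate, which sets C6 (R) and C7 (S), while the neopentyl C1 ketone cannot take the axial position against the ligand, and acid then closes the lactone and removes the triethylsilyl group; the closest known reactions are stoichiometric CrCl2 Barbier/Nozaki–Hiyama–Kishi macrocyclisations of 2-(bromomethyl)enoates and the intermolecular electrochemical Nozaki–Hiyama–Kishi coupling.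

Step 16
Reactants: 21 (3aR,4S,6R,9S,10S,11aR)-9-[(tert-butyldimethylsilyl)oxy]-4-hydroxy-6,10-dimethyl-3-methylidene-2,7-dioxododecahydrocyclodeca[b]furan-6-yl acetate; 22 angelic acid
Product: 24 (3aS,4S,6R,9S,10S,11aR)-6-acetoxy-9-[(tert-butyldimethylsilyl)oxy]-6,10-dimethyl-3-methylidene-2,7-dioxododecahydrocyclodeca[b]furan-4-yl (2Z)-2-methylbut-2-enoate, via mixed anhydride 23 (not isolated)
Conditions: 22, 2,4,6-Cl3C6H2COCl, Et3N, toluene, rt, 2 h; then 21, 80 °C
Reagents that add atoms: none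
Why: Yamaguchi esterification through the hindered mixed anhydride, without DMAP, acylates the only free hydroxyl (C8) with retention and without Z → E isomerisation to the tiglate.

Step 17
Reactants: 24 (3aS,4S,6R,9S,10S,11aR)-6-acetoxy-9-[(tert-butyldimethylsilyl)oxy]-6,10-dimethyl-3-methylidene-2,7-dioxododecahydrocyclodeca[b]furan-4-yl (2Z)-2-methylbut-2-enoate
Product: 25 (3aS,4S,6R,9S,10S,11aR)-6-acetoxy-9-hydroxy-6,10-dimethyl-3-methylidene-2,7-dioxododecahydrocyclodeca[b]furan-4-yl (2Z)-2-methylbut-2-enoate (CNP0141210.5)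
Conditions: HF·pyridine, pyridine, THF, 0 °C → rt
Reagents that add atoms: none
Why: Buffered fluoride desilylation frees the C3 hydroxyl under non-basic conditions that spare the β-hydroxy ketone, both esters and the methylene lactone.

## Compound list

1 | (R)-3-bromo-2-methylpropan-1-ol | BrC[C@H](C)CO | starting material
2 | vinylmagnesium bromide | C=C[Mg]Br | starting material
3 | (S)-2-methylpent-4-en-1-ol | C=CC[C@H](C)CO | intermediate
4 | (S)-2-methylpent-4-enal | C=CC[C@H](C)C=O | intermediate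
5 | (S)-5-(hydroxymethyl)dihydrofuran-2(3H)-one | OC[C@@H]1CCC(=O)O1 | starting material
6 | (S)-5-{[(triethylsilyl)oxy]methyl}dihydrofuran-2(3H)-one | CC[Si](CC)(CC)OC[C@@H]1CCC(=O)O1 | intermediate
7 | (3R,5S)-3-methyl-5-{[(triethylsilyl)oxy]methyl}dihydrofuran-2(3H)-one | O=C1[C@H](C)C[C@H](O1)CO[Si](CC)(CC)CC | intermediate
8 | (3R,5S)-3-hydroxy-3-methyl-5-{[(triethylsilyl)oxy]methyl}dihydrofuran-2(3H)-one | O=C1[C@](C)(O)C[C@H](O1)CO[Si](CC)(CC)CC | intermediate
9 | (3R,5S)-3,5-dihydroxy-3-methyl-6-[(triethylsilyl)oxy]hexan-2-one | CC(=O)[C@](C)(O)C[C@H](O)CO[Si](CC)(CC)CC | intermediate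
10 | (3R,5S)-3-hydroxy-3-methyl-5,6-bis[(triethylsilyl)oxy]hexan-2-one | CC(=O)[C@](C)(O)C[C@H](O[Si](CC)(CC)CC)CO[Si](CC)(CC)CC | intermediate
11 | (3R,5S)-3-methyl-2-oxo-5,6-bis[(triethylsilyl)oxy]hexan-3-yl acetate | CC(=O)[C@](C)(OC(C)=O)C[C@H](O[Si](CC)(CC)CC)CO[Si](CC)(CC)CC | intermediate
12 | (3R,5S)-3-methyl-5,6-bis[(triethylsilyl)oxy]-2-[(trimethylsilyl)oxy]hex-1-en-3-yl acetate | C=C(O[Si](C)(C)C)[C@](C)(OC(C)=O)C[C@H](O[Si](CC)(CC)CC)CO[Si](CC)(CC)CC | intermediate (not isolated)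
13 | (2S,4R,7S,8S)-7-hydroxy-4,8-dimethyl-5-oxo-1,2-bis[(triethylsilyl)oxy]undec-10-en-4-yl acetate | C=CC[C@H](C)[C@@H](O)CC(=O)[C@](C)(OC(C)=O)C[C@H](O[Si](CC)(CC)CC)CO[Si](CC)(CC)CC | intermediate
14 | (2S,4R,7S,8S)-7-[(tert-butyldimethylsilyl)oxy]-4,8-dimethyl-5-oxo-1,2-bis[(triethylsilyl)oxy]undec-10-en-4-yl acetate | C=CC[C@H](C)[C@@H](O[Si](C)(C)C(C)(C)C)CC(=O)[C@](C)(OC(C)=O)C[C@H](O[Si](CC)(CC)CC)CO[Si](CC)(CC)CC | intermediate
15 | (2S,4R,7S,8S)-7-[(tert-butyldimethylsilyl)oxy]-4,8-dimethyl-1,5-dioxo-2-[(triethylsilyl)oxy]undec-10-en-4-yl acetate | C=CC[C@H](C)[C@@H](O[Si](C)(C)C(C)(C)C)CC(=O)[C@](C)(OC(C)=O)C[C@H](O[Si](CC)(CC)CC)C=O | intermediate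
16 | methyl acrylate | C=CC(=O)OC | starting material
17 | methyl (4S,6R,9S,10S)-6-acetoxy-9-[(tert-butyldimethylsilyl)oxy]-3-hydroxy-6,10-dimethyl-2-methylidene-7-oxo-4-[(triethylsilyl)oxy]tridec-12-enoate (both C3 epimers) | C=CC[C@H](C)[C@@H](O[Si](C)(C)C(C)(C)C)CC(=O)[C@](C)(OC(C)=O)C[C@H](O[Si](CC)(CC)CC)C(O)C(=C)C(=O)OC | intermediate
18 | methyl (2Z,4S,6R,9S,10S)-6-acetoxy-2-(bromomethyl)-9-[(tert-butyldimethylsilyl)oxy]-6,10-dimethyl-7-oxo-4-[(triethylsilyl)oxy]trideca-2,12-dienoate | C=CC[C@H](C)[C@@H](O[Si](C)(C)C(C)(C)C)CC(=O)[C@](C)(OC(C)=O)C[C@H](O[Si](CC)(CC)CC)/C=C(\CBr)C(=O)OC | intermediate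
19 | methyl (2Z,4S,6R,9S,10S)-6-acetoxy-2-(bromomethyl)-9-[(tert-butyldimethylsilyl)oxy]-6,10-dimethyl-7,12-dioxo-4-[(triethylsilyl)oxy]dodec-2-enoate | O=CC[C@H](C)[C@@H](O[Si](C)(C)C(C)(C)C)CC(=O)[C@](C)(OC(C)=O)C[C@H](O[Si](CC)(CC)CC)/C=C(\CBr)C(=O)OC | intermediate
20 | methyl 2-[(1S,2R,4S,5S,8R,10S)-8-acetoxy-5-[(tert-butyldimethylsilyl)oxy]-4,8-dimethyl-7-oxo-10-[(triethylsilyl)oxy]-2-[(trimethylsilyl)oxy]cyclodecyl]prop-2-enoate | COC(=O)C(=C)[C@H]1[C@H](O[Si](C)(C)C)C[C@H](C)[C@@H](O[Si](C)(C)C(C)(C)C)CC(=O)[C@](C)(OC(C)=O)C[C@@H]1O[Si](CC)(CC)CC | intermediate (not isolated)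
21 | (3aR,4S,6R,9S,10S,11aR)-9-[(tert-butyldimethylsilyl)oxy]-4-hydroxy-6,10-dimethyl-3-methylidene-2,7-dioxododecahydrocyclodeca[b]furan-6-yl acetate (3aR only by the sequence rule; same geometry as in 25) | C=C1C(=O)O[C@@H]2C[C@H](C)[C@@H](O[Si](C)(C)C(C)(C)C)CC(=O)[C@](C)(OC(C)=O)C[C@H](O)[C@@H]12 | intermediate
22 | angelic acid, (2Z)-2-methylbut-2-enoic acid | C/C=C(/C)C(=O)O | starting material
23 | (2Z)-2-methylbut-2-enoic 2,4,6-trichlorobenzoic anhydride | C/C=C(/C)C(=O)OC(=O)c1c(Cl)cc(Cl)cc1Cl | intermediate (not isolated)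
24 | (3aS,4S,6R,9S,10S,11aR)-6-acetoxy-9-[(tert-butyldimethylsilyl)oxy]-6,10-dimethyl-3-methylidene-2,7-dioxododecahydrocyclodeca[b]furan-4-yl (2Z)-2-methylbut-2-enoate | C=C1C(=O)O[C@@H]2C[C@H](C)[C@@H](O[Si](C)(C)C(C)(C)C)CC(=O)[C@](C)(OC(C)=O)C[C@H](OC(=O)/C(C)=C\C)[C@@H]12 | intermediate
25 | (3aS,4S,6R,9S,10S,11aR)-6-acetoxy-9-hydroxy-6,10-dimethyl-3-methylidene-2,7-dioxododecahydrocyclodeca[b]furan-4-yl (2Z)-2-methylbut-2-enoate (CNP0141210.5) | C=C1C(=O)O[C@@H]2C[C@H](C)[C@@H](O)CC(=O)[C@](C)(OC(C)=O)C[C@H](OC(=O)/C(C)=C\C)[C@@H]12 | target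

## Step count and risks

Total step count: 17 (steps 1–2 make aldehyde 4; steps 3–17 are linear).
Longest linear sequence: 15 steps (5 → 25).

**Step 15 (proposed new electrochemical macrocyclisation).** It can fail through electrode passivation or oligomers. It can also fail through 5-exo attack of the allylchromium on the C1 ketone, and the fallback below does not remove that risk. The addition may also take the other allyl face and give the 6,7-bis-epimer. The fallback uses known chemistry and gives up electrosynthesis for the stoichiometric reagent. It sets out from 19, which is added by syringe pump (2 mM final) to CrCl2 (8 equiv) in degassed THF–DMF at rt; this is the established Nozaki–Hiyama–Kishi/Barbier macrocyclisation used for germacranolide rings. After quenching it gives methyl 2-[(1S,2R,4S,5S,8R,10S)-8-acetoxy-5-[(tert-butyldimethylsilyl)oxy]-2-hydroxy-4,8-dimethyl-7-oxo-10-[(triethylsilyl)oxy]cyclodecyl]prop-2-enoate, the ring-closed hydroxy ester F1. The same 1 M HCl/THF treatment lactonises it and removes the triethylsilyl group, so the route is rejoined at 21.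

**Step 12 (Morita–Baylis–Hillman reaction).** The α-branched α-silyloxy aldehyde may react slowly, and long exposure to DABCO risks epimerisation at C8 or silyl migration. The fallback builds the same adduct by an aldol/selenoxide route. It sets out from 15: the lithium enolate of methyl 2-(phenylselanyl)propanoate (LiN(iPr)2, THF, –78 °C) adds to the aldehyde within minutes to give methyl (4S,6R,9S,10S)-6-acetoxy-9-[(tert-butyldimethylsilyl)oxy]-3-hydroxy-2,6,10-trimethyl-7-oxo-2-(phenylselanyl)-4-[(triethylsilyl)oxy]tridec-12-enoate, the β-hydroxy α-selanyl ester F2. Oxidation with H2O2 and pyridine in CH2Cl2 at 0 °C gives the selenoxide, which eliminates toward the methyl group and away from the carbinol, and the route is rejoined at 17.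

**Step 16 (angeloylation).** In 21 the C8 hydroxyl is hindered and can sit in a transannular hemiketal with the C1 ketone; heating with Et3N risks angelate → tiglate isomerisation and β-elimination of the C3 silyloxy group. The fallback builds the Z-alkene on the molecule instead of transferring it. It sets out from 21, which is esterified at 0 °C with 2-[bis(2,2,2-trifluoroethoxy)phosphoryl]propanoic acid (DCC, DMAP, CH2Cl2) to give (3aS,4S,6R,9S,10S,11aR)-6-acetoxy-9-[(tert-butyldimethylsilyl)oxy]-6,10-dimethyl-3-methylidene-2,7-dioxododecahydrocyclodeca[b]furan-4-yl 2-[bis(2,2,2-trifluoroethoxy)phosphoryl]propanoate, the phosphonopropanoate F3. A Still–Gennari olefination (KN(SiMe3)2, 18-crown-6, THF, –78 °C, then acetaldehyde) gives the (Z)-2-methylbut-2-enoate, and the route is rejoined at 24.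

## Further compounds

F1 | step 15 | methyl 2-[(1S,2R,4S,5S,8R,10S)-8-acetoxy-5-[(tert-butyldimethylsilyl)oxy]-2-hydroxy-4,8-dimethyl-7-oxo-10-[(triethylsilyl)oxy]cyclodecyl]prop-2-enoate | COC(=O)C(=C)[C@H]1[C@H](O)C[C@H](C)[C@@H](O[Si](C)(C)C(C)(C)C)CC(=O)[C@](C)(OC(C)=O)C[C@@H]1O[Si](CC)(CC)CC
F2 | step 12 | methyl (4S,6R,9S,10S)-6-acetoxy-9-[(tert-butyldimethylsilyl)oxy]-3-hydroxy-2,6,10-trimethyl-7-oxo-2-(phenylselanyl)-4-[(triethylsilyl)oxy]tridec-12-enoate (C2/C3 epimers) | C=CC[C@H](C)[C@@H](O[Si](C)(C)C(C)(C)C)CC(=O)[C@](C)(OC(C)=O)C[C@H](O[Si](CC)(CC)CC)C(O)C(C)([Se]c1ccccc1)C(=O)OC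
F3 | step 16 | (3aS,4S,6R,9S,10S,11aR)-6-acetoxy-9-[(tert-butyldimethylsilyl)oxy]-6,10-dimethyl-3-methylidene-2,7-dioxododecahydrocyclodeca[b]furan-4-yl 2-[bis(2,2,2-trifluoroethoxy)phosphoryl]propanoate (both epimers at the phosphonate carbon) | C=C1C(=O)O[C@@H]2C[C@H](C)[C@@H](O[Si](C)(C)C(C)(C)C)CC(=O)[C@](C)(OC(C)=O)C[C@H](OC(=O)C(C)P(=O)(OCC(F)(F)F)OCC(F)(F)F)[C@@H]12
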